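The runs stem from a simulated flask for an exercise, and the scatter is random.

If a flask sends half of its charge to target, we make that the zero of our scale, and the spring run, at 50.4 % in its last reading, is such a flask.

| flask | starting material | precatalyst | remark | time |
|---|---|---|---|---|
| dawn | 0.10 M | 0.20 mM | run made earlier |  |
| spring | 0.10 M | 0.13 mM | run made earlier |  |
| noon | 0.10 M | 0.30 mM | run made earlier |  |
| summer | 0.20 M | 0.20 mM | run made earlier |  |
| Saturday's | 0.10 M | 0.20 mM | everything together in a closed stirred flask, run for 40 min | 40 min |
| Thursday's | 0.10 M | 0.20 mM | one stirred flow tank at steady state, fed with the mixture as stated, mean residence time 40 min |  |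
| Monday's | 0.10 M | 0.20 mM | a single well-mixed tank run continuously and read at steady state, 120 min in it on average |  |
| Wednesday's | 0.10 M (fed, over 32.0 min) | 0.20 mM | all but starting material at the start; starting material goes in evenly over 32.0 min, the run ends at 40 min | 40 min |

- dawn (time / min: target / %): 10.0: 36.3; 20.0: 56.3; 30.0: 58.1; 40.0: 57.6
- spring (time / min: target / %): 2.00: 3.6; 4.00: 5.7; 10.0: 26.7; 25.0: 50.4
- noon (time / min: target / %): 2.00: 3.5; 4.00: 15.4; 10.0: 50.5; 25.0: 62.1
- summer (time / min: target / %): 6.00: 14.4; 12.0: 31.2; 20.0: 40.9; 25.0: 41.9

(standard deviation of a reading: 1 percentage point)

- the set-up with the highest amount of target at the outlet or at the end, in percent of the starting material put in ("none" if the first two lie within 2 percentage points) (Saturday's / Thursday's / Monday's / Wednesday's / none)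
- amount of target at the outlet or at the end, in percent of the starting material put in, Saturday's
- amount of target at the outlet or at the end, in percent of the starting material put in, Thursday's
- amount of target at the outlet or at the end, in percent of the starting material put in, Monday's
- amount of target at the outlet or at the end, in percent of the starting material put in, Wednesday's

- the stated concentrations are those of everything mixed, before any reaction; amounts are the same in each set-up
- the feed brings no volume worth counting
- the earlier runs were made in a closed, stirred flask

We rate each closed run by its load, the starting material charged per precatalyst charged (the substrate-to-catalyst ratio). The spring run then gives the even-split load, 769, taking its last reading as its end. The last readings fall as load rises, from noon's 62.1 % to dawn's 57.6 % and summer's 41.9 %. Dawn, at load 500, and summer, at load 1000, give a cost of 0.031 percentage points per unit of load. Counted from the even split, this line gives 63.7 % for noon, which was not used to draw it and read 62.1 %.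

Saturday's repeats dawn's recipe, so we expect dawn's value. The other three recipes have the same charge, but the feed or the tank keeps the starting material thin. We therefore bracket them. From below, the even split tightens to dawn's 57.6 %, on our assumption that thinning does no harm. From above, the bound stays at 100 %, and we cannot tighten it by hand. The line carried to zero load gives 74.2 %, but that is an estimate far outside the loads it was drawn from, not a bound. The bracket does not rank them.

The forecast gives 58 % for Saturday's, 67 % for Thursday's, 84 % for Monday's and 73 % for Wednesday's, and names Monday's best, “assuming the catalyst survives”. All its values for these three lie inside the bracket, and its Monday's value stands above our estimate, while its Thursday's and Wednesday's values lie below it.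

The flask gives 57.4 % for Saturday's, 58.4 % for Thursday's, 66.8 % for Monday's and 71.3 % for Wednesday's, so Wednesday's is best, and the three tank and feed values lie above dawn's reading and below our estimate.

    starting material + free catalyst → catalyst intermediate (k = 51.0 L mol⁻¹ s⁻¹)
    precatalyst → free catalyst (k = 5.60 × 10⁻⁴ s⁻¹)
    starting material + target → side product (k = 0.0220 L mol⁻¹ s⁻¹)
    catalyst intermediate ⇌ free catalyst + target (K = 1.10 M, k = 24.0 s⁻¹)

Monday's tank stood at 0.00149 M of starting material, less than the 0.0175 M at the peak of Wednesday's, yet it ended lower. On our line, Wednesday's result matches a closed flask of load 90.0, although its charge has load 500. The neighbour charged with 8.0 × 10⁻⁴ M of precatalyst has load 125, where the line gives 70.2 % and the flask gave 73.4 %.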